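## Retrosynthetic overview

1. Target 30 ← nonaacetate 29 ← Heck coupling of aryl bromide 27 with 4-acetoxystyrene. The stilbene is attached last, after BBr3 demethylation of 25, because a stilbene next to a 2-aryl-dihydrobenzofuran is prone to acid-induced cyclisation.
2. 25 ← bis(N-nitroso-1,3-benzoxazine) 23 by double nitrogen deletion. Each dihydrofuran ring (O1–C2–C3–C3a–C7a) comes from a six-membered 3,4-dihydro-2H-1,3-benzoxazine (O1–C2–N3–C4–C4a–C8a) by loss of N3 as N2, which forges both C2–C3 bonds in one operation.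
3. Enabling feature: in both dihydrofurans C2 (O-bound, aryl-bearing) and C3 (bound to the fused arene and a 3,5-dioxygenated aryl) are benzylic, carry no β-hydrogen, and sit next to the phenolic oxygen of the fused ring. One nitrogen can therefore bridge them as a cyclic N,O-acetal (aminophenol + aryl aldehyde) and leave as N2 through a doubly stabilised radical pair.
4. 23 ← aminophenol 21 + aldehyde 13; 13 ← aminophenol 9 + aldehyde 10. The two C–N stereocentres (future C3 and C3′) come from (R)-tert-butanesulfinamide; the two C2 centres are relayed from them.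
5. Ring order: oxazine on the central resorcinol ring, then oxazine on the bromoresorcinol ring, both contracted together to the two dihydrofurans, stilbene last.

Key step: step 15

Assumption: the facial sense of the two N-sulfinyl imine additions is taken from the usual open (ArLi, THF; step 4) and closed (ArMgBr, CH2Cl2; step 12) transition-state models; if either proves reversed, (S)-tert-butanesulfinamide is used for that fragment and nothing else changes.

## Route

Step 1
Reactants: 1 3,5-dimethoxybenzaldehyde; 2 (R)-tert-butanesulfinamide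
Product: 3 (R,E)-N-(3,5-dimethoxybenzylidene)-2-methylpropane-2-sulfinamide
Conditions: Ti(OEt)4, THF, rt
Reagents that add atoms: none
Why: Ti(OEt)4-mediated condensation of an aryl aldehyde with tert-butanesulfinamide (Ellman N-sulfinyl imine formation) gives the (E)-aldimine and does not touch the sulfur stereocentre.

Step 2
Reactants: 4 2-hydroxy-4-methoxybenzaldehyde
Product: 5 4-methoxy-2-(methoxymethoxy)benzaldehyde
Conditions: NaH, MOMCl, DMF, 0 °C
Reagents that add atoms: chloromethyl methyl ether (COCCl)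
Why: Williamson-type O-alkylation of the sodium phenoxide; the MOM ether later directs lithiation and comes off together with the sulfinyl group.

Step 3
Reactants: 5 4-methoxy-2-(methoxymethoxy)benzaldehyde
Product: 6 1-(dimethoxymethyl)-4-methoxy-2-(methoxymethoxy)benzene
Conditions: HC(OMe)3, MeOH, PPTS (cat.), rt
Reagents that add atoms: trimethyl orthoformate (COC(OC)OC)
Why: acid-catalysed acetalisation masks the aldehyde against n-BuLi, and PPTS at room temperature leaves the aryl MOM ether intact.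

Step 4
Reactants: 6 1-(dimethoxymethyl)-4-methoxy-2-(methoxymethoxy)benzene; 3 (R,E)-N-(3,5-dimethoxybenzylidene)-2-methylpropane-2-sulfinamide
Product: 8 (R)-N-[(S)-(3,5-dimethoxyphenyl)[3-(dimethoxymethyl)-6-methoxy-2-(methoxymethoxy)phenyl]methyl]-2-methylpropane-2-sulfinamide, via [3-(dimethoxymethyl)-6-methoxy-2-(methoxymethoxy)phenyl]lithium 7 (not isolated)
Conditions: n-BuLi, THF, 0 °C; then 3, −78 °C
Reagents that add atoms: none
Why: directed ortho-metalation at the ring position flanked by OMOM and OMe, then 1,2-addition of the aryllithium to the N-sulfinyl aldimine (Ellman addition); in THF the open transition state is expected to set the carbinamine carbon as (S) under control of the (R)-sulfinyl group.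

Step 5
Reactants: 8 the sulfinamide from step 4
Product: 9 2-[(S)-amino(3,5-dimethoxyphenyl)methyl]-6-(dimethoxymethyl)-3-methoxyphenol
Conditions: HCl (4 M in dioxane), dry MeOH, 0 °C → rt; then NaHCO3
Reagents that add atoms: none
Why: acidic methanolysis removes the N-sulfinyl group and the aryl MOM ether while dry methanol keeps the dimethyl acetal, and the ammonium salt of this Betti-type base does not ionise at the benzylic carbon, so the stereocentre is safe.

Step 6
Reactants: 9 the aminophenol from step 5; 10 2,4-dimethoxybenzaldehyde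
Product: 12 (2R,4S)-2-(2,4-dimethoxyphenyl)-4-(3,5-dimethoxyphenyl)-8-(dimethoxymethyl)-5-methoxy-3-nitroso-3,4-dihydro-2H-1,3-benzoxazine, via N–H benzoxazine ring tautomer 11 (not isolated)
Conditions: 4 Å MS, CH2Cl2, rt; then t-BuONO, AcOH (cat.), 0 °C → rt, dark, Ar
Reagents that add atoms: tert-butyl nitrite (CC(C)(C)ON=O)
Why: condensation of a Betti-type aminophenol with an aryl aldehyde gives the ring–chain tautomeric 1,3-oxazine, and N-nitrosation (known for oxazolidines and tetrahydro-1,3-oxazines) traps the ring form, at N–H directly or through phenol capture of the N-nitrosoiminium ion of the imine; C2 is set under thermodynamic control, expected trans to the C4 aryl group that the peri methoxy group pushes pseudo-axial.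

Step 7
Reactants: 12 the N-nitroso oxazine acetal from step 6
Product: 13 (2R,4S)-2-(2,4-dimethoxyphenyl)-4-(3,5-dimethoxyphenyl)-5-methoxy-3-nitroso-3,4-dihydro-2H-1,3-benzoxazine-8-carbaldehyde
Conditions: PPTS (cat.), acetone/H2O, rt
Reagents that add atoms: water (O)
Why: hydrolysis of an electron-rich aryl dimethyl acetal under very mild acid, which the N-nitroso N,O-acetal (nitrogen lone pair engaged by the nitroso group) should survive.

Step 8
Reactants: 14 1-bromo-3,5-dimethoxybenzene
Product: 15 2-bromo-4,6-dimethoxybenzaldehyde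
Conditions: POCl3, DMF, 0 → 90 °C; aq. NaOAc
Reagents that add atoms: N,N-dimethylformamide (CN(C)C=O); water (O)
Why: Vilsmeier–Haack formylation at the position para to one methoxy group and ortho to the other, next to bromine, the usual site for this arene.

Step 9
Reactants: 15 2-bromo-4,6-dimethoxybenzaldehyde
Product: 16 2-bromo-6-hydroxy-4-methoxybenzaldehyde
Conditions: BCl3, CH2Cl2, −78 → 0 °C; H2O
Reagents that add atoms: none
Why: chelation-directed Lewis-acid demethylation cleaves only the methyl ether ortho to the formyl group.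

Step 10
Reactants: 16 2-bromo-6-hydroxy-4-methoxybenzaldehyde
Product: 17 2-bromo-4-methoxy-6-(methoxymethoxy)benzaldehyde
Conditions: NaH, MOMCl, DMF, 0 °C
Reagents that add atoms: chloromethyl methyl ether (COCCl)
Why: O-alkylation of the phenoxide with MOMCl as in step 2.

Step 11
Reactants: 17 2-bromo-4-methoxy-6-(methoxymethoxy)benzaldehyde; 2 (R)-tert-butanesulfinamide
Product: 18 (R,E)-N-[2-bromo-4-methoxy-6-(methoxymethoxy)benzylidene]-2-methylpropane-2-sulfinamide
Conditions: Ti(OEt)4, THF, 65 °C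
Reagents that add atoms: none
Why: Ellman N-sulfinyl imine formation; heating with Ti(OEt)4 overcomes the di-ortho substitution of the aldehyde.

Step 12
Reactants: 18 the sulfinimine from step 11; 14 1-bromo-3,5-dimethoxybenzene
Product: 20 (R)-N-[(S)-[2-bromo-4-methoxy-6-(methoxymethoxy)phenyl](3,5-dimethoxyphenyl)methyl]-2-methylpropane-2-sulfinamide, via (3,5-dimethoxyphenyl)magnesium bromide 19 (not isolated)
Conditions: 14, Mg, THF; then 18, CH2Cl2, −48 °C → rt
Reagents that add atoms: none
Why: Grignard addition to an N-sulfinyl aldimine in a non-coordinating solvent through the closed six-membered Mg–O=S transition state (Ellman addition), which from the (R)-sulfinyl group sets the carbinamine carbon as (S); the aryl bromide of 18 does not exchange with an aryl Grignard reagent at this temperature.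

Step 13
Reactants: 20 the sulfinamide from step 12
Product: 21 2-[(S)-amino(3,5-dimethoxyphenyl)methyl]-3-bromo-5-methoxyphenol
Conditions: HCl (4 M in dioxane), MeOH, 0 °C → rt; then NaHCO3
Reagents that add atoms: none
Why: acidic methanolysis of the N-sulfinyl group and of the MOM ether as in step 5.

Step 14
Reactants: 21 the aminophenol from step 13; 13 the aldehyde from step 7
Product: 23 (2R,4S)-5-bromo-2-[(2R,4S)-2-(2,4-dimethoxyphenyl)-4-(3,5-dimethoxyphenyl)-5-methoxy-3-nitroso-3,4-dihydro-2H-1,3-benzoxazin-8-yl]-4-(3,5-dimethoxyphenyl)-7-methoxy-3-nitroso-3,4-dihydro-2H-1,3-benzoxazine, via N–H oxazine ring tautomer 22 (not isolated)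
Conditions: 4 Å MS, CH2Cl2, 40 °C; then t-BuONO, AcOH (cat.), 0 °C → rt, dark, Ar
Reagents that add atoms: tert-butyl nitrite (CC(C)(C)ON=O)
Why: the same condensation and ring-form trapping by N-nitrosation as in step 6; the peri bromine takes the role of the peri methoxy group in favouring the trans-2,4-diaryl oxazine, and the first N-nitroso oxazine is inert to these conditions.

Step 15
Reactants: 23 the bis(N-nitroso-1,3-benzoxazine) from step 14
Product: 25 (2S,3S)-4-bromo-2-[(2S,3S)-2-(2,4-dimethoxyphenyl)-3-(3,5-dimethoxyphenyl)-4-methoxy-2,3-dihydro-1-benzofuran-7-yl]-3-(3,5-dimethoxyphenyl)-6-methoxy-2,3-dihydro-1-benzofuran, via bis(1,1-diazene) 24 (not isolated)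
Conditions: Na2S2O4, NaOH (aq.), EtOH/THF, 65 °C, Ar
Reagents that add atoms: none
Why: Proposed new method: dithionite reduces each N–N=O group to a 1,1-diazene whose two C–N bonds are benzylic (one also α-aryloxy), so N2 is lost readily and the singlet C2/C4 radical pair, held about 2.4 Å apart by the O1–C8a–C4a bridge, collapses to the C2–C3 bond of the dihydrofuran. The closest known reaction type is the dithionite reduction of N-nitroso-2,6-diarylpiperidines and N-nitrosodibenzylamines (and the oxidation of the matching N-amino compounds) to 1,2-diarylcyclopentanes and bibenzyls with retention, together with modern nitrogen deletion of benzylic secondary amines; it has not been shown on cyclic N,O-acetals, hence the label. Each of the two dihydrofuran rings closes by radical–radical recombination across the vacated nitrogen, a 6 → 5 ring contraction and not a polar cyclisation. C3 and C3′ keep the configuration set in steps 4 and 12 because collapse should be faster than rotation about the benzylic C–aryl bond, and C2 and C2′ should emerge trans to them by least-motion closure from the trans-2,4-diaryl oxazines. The step needs recombination to win over hydrogen transfer and fragmentation, which the substrate secures because neither radical centre has a β-hydrogen and the α-aryloxy radical has no productive scission. Any cis isomer formed at C2 or C2′ is corrected in step 16.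

Step 16
Reactants: 25 the permethylated bromo-bis(dihydrobenzofuran) from step 15
Product: 26 the octaphenol: (2S,3S)-4-bromo-2-[(2S,3S)-2-(2,4-dihydroxyphenyl)-3-(3,5-dihydroxyphenyl)-4-hydroxy-2,3-dihydro-1-benzofuran-7-yl]-3-(3,5-dihydroxyphenyl)-2,3-dihydro-1-benzofuran-6-ol
Conditions: BBr3, CH2Cl2, −78 °C → rt; MeOH, H2O
Reagents that add atoms: none
Why: BBr3 cleavage of all eight aryl methyl ethers, safe here because no stilbene is present yet; reversible ionisation of the C2–O bonds (ortho,para-oxygenated 2-aryl groups) under these conditions also converts any cis-dihydrofuran into the more stable 2,3-trans isomer without touching C3 or C3′.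

Step 17
Reactants: 26 the octaphenol from step 16
Product: 27 the octaacetate of 26
Conditions: Ac2O, pyridine, DMAP (cat.), rt
Reagents that add atoms: acetic anhydride (CC(=O)OC(C)=O)
Why: DMAP-catalysed peracetylation of the eight phenols gives a stable, non-chelating substrate for the palladium step.

Step 18
Reactants: 27 the octaacetate bromide; 28 4-acetoxystyrene
Product: 29 the nonaacetate of the target, (E)-stilbene in place
Conditions: Pd2(dba)3 (cat.), P(t-Bu)3·HBF4 (cat.), Cy2NMe, dioxane, 80 °C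
Reagents that add atoms: none
Why: Mizoroki–Heck coupling under conditions used for hindered aryl bromides; syn insertion and syn β-hydride elimination give the (E)-stilbene, and no stereocentre is epimerisable under the weakly basic conditions.

Step 19
Reactants: 29 the nonaacetate from step 18
Product: 30 CNP0397447.1 (target)
Conditions: K2CO3 (cat.), degassed MeOH, 0 °C → rt; then AcOH
Reagents that add atoms: none
Why: base-catalysed transesterification (Zemplén-type deacetylation) frees the nine phenols without acid, so the stilbene–dihydrobenzofuran array, which cyclises under acid, stays intact.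

## Compound list

1 | 3,5-dimethoxybenzaldehyde | COc1cc(C=O)cc(OC)c1 | starting material
2 | (R)-tert-butanesulfinamide | CC(C)(C)[S@@](=O)N | starting material
3 | (R,E)-N-(3,5-dimethoxybenzylidene)-2-methylpropane-2-sulfinamide | CC(C)(C)[S@@](=O)/N=C/c1cc(OC)cc(OC)c1 | intermediate
4 | 2-hydroxy-4-methoxybenzaldehyde | COc1ccc(C=O)c(O)c1 | starting material
5 | 4-methoxy-2-(methoxymethoxy)benzaldehyde | COCOc1cc(OC)ccc1C=O | intermediate
6 | 1-(dimethoxymethyl)-4-methoxy-2-(methoxymethoxy)benzene | COCOc1cc(OC)ccc1C(OC)OC | intermediate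
7 | [3-(dimethoxymethyl)-6-methoxy-2-(methoxymethoxy)phenyl]lithium | [Li]c1c(OC)ccc(C(OC)OC)c1OCOC | intermediate
8 | (R)-N-[(S)-(3,5-dimethoxyphenyl)[3-(dimethoxymethyl)-6-methoxy-2-(methoxymethoxy)phenyl]methyl]-2-methylpropane-2-sulfinamide | CC(C)(C)[S@@](=O)N[C@@H](c1cc(OC)cc(OC)c1)c1c(OC)ccc(C(OC)OC)c1OCOC | intermediate
9 | 2-[(S)-amino(3,5-dimethoxyphenyl)methyl]-6-(dimethoxymethyl)-3-methoxyphenol | N[C@@H](c1cc(OC)cc(OC)c1)c1c(OC)ccc(C(OC)OC)c1O | intermediate
10 | 2,4-dimethoxybenzaldehyde | COc1ccc(C=O)c(OC)c1 | starting material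
11 | (2R,4S)-2-(2,4-dimethoxyphenyl)-4-(3,5-dimethoxyphenyl)-8-(dimethoxymethyl)-5-methoxy-3,4-dihydro-2H-1,3-benzoxazine (ring tautomer of the imine) | COc1ccc(C(OC)OC)c2O[C@H](c3ccc(OC)cc3OC)N[C@@H](c3cc(OC)cc(OC)c3)c12 | intermediate
12 | (2R,4S)-2-(2,4-dimethoxyphenyl)-4-(3,5-dimethoxyphenyl)-8-(dimethoxymethyl)-5-methoxy-3-nitroso-3,4-dihydro-2H-1,3-benzoxazine | COc1ccc(C(OC)OC)c2O[C@H](c3ccc(OC)cc3OC)N(N=O)[C@@H](c3cc(OC)cc(OC)c3)c12 | intermediate
13 | (2R,4S)-2-(2,4-dimethoxyphenyl)-4-(3,5-dimethoxyphenyl)-5-methoxy-3-nitroso-3,4-dihydro-2H-1,3-benzoxazine-8-carbaldehyde | COc1ccc(C=O)c2O[C@H](c3ccc(OC)cc3OC)N(N=O)[C@@H](c3cc(OC)cc(OC)c3)c12 | intermediate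
14 | 1-bromo-3,5-dimethoxybenzene | COc1cc(Br)cc(OC)c1 | starting material
15 | 2-bromo-4,6-dimethoxybenzaldehyde | COc1cc(Br)c(C=O)c(OC)c1 | intermediate
16 | 2-bromo-6-hydroxy-4-methoxybenzaldehyde | COc1cc(O)c(C=O)c(Br)c1 | intermediate
17 | 2-bromo-4-methoxy-6-(methoxymethoxy)benzaldehyde | COCOc1cc(OC)cc(Br)c1C=O | intermediate
18 | (R,E)-N-[2-bromo-4-methoxy-6-(methoxymethoxy)benzylidene]-2-methylpropane-2-sulfinamide | CC(C)(C)[S@@](=O)/N=C/c1c(Br)cc(OC)cc1OCOC | intermediate
19 | (3,5-dimethoxyphenyl)magnesium bromide | COc1cc([Mg]Br)cc(OC)c1 | intermediate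
20 | (R)-N-[(S)-[2-bromo-4-methoxy-6-(methoxymethoxy)phenyl](3,5-dimethoxyphenyl)methyl]-2-methylpropane-2-sulfinamide | CC(C)(C)[S@@](=O)N[C@@H](c1cc(OC)cc(OC)c1)c1c(Br)cc(OC)cc1OCOC | intermediate
21 | 2-[(S)-amino(3,5-dimethoxyphenyl)methyl]-3-bromo-5-methoxyphenol | N[C@@H](c1cc(OC)cc(OC)c1)c1c(Br)cc(OC)cc1O | intermediate
22 | (2R,4S)-5-bromo-2-[(2R,4S)-2-(2,4-dimethoxyphenyl)-4-(3,5-dimethoxyphenyl)-5-methoxy-3-nitroso-3,4-dihydro-2H-1,3-benzoxazin-8-yl]-4-(3,5-dimethoxyphenyl)-7-methoxy-3,4-dihydro-2H-1,3-benzoxazine (N–H ring tautomer) | COc1cc(Br)c2[C@H](c3cc(OC)cc(OC)c3)N[C@@H](c3ccc(OC)c4c3O[C@H](c3ccc(OC)cc3OC)N(N=O)[C@H]4c3cc(OC)cc(OC)c3)Oc2c1 | intermediate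
23 | (2R,4S)-5-bromo-2-[(2R,4S)-2-(2,4-dimethoxyphenyl)-4-(3,5-dimethoxyphenyl)-5-methoxy-3-nitroso-3,4-dihydro-2H-1,3-benzoxazin-8-yl]-4-(3,5-dimethoxyphenyl)-7-methoxy-3-nitroso-3,4-dihydro-2H-1,3-benzoxazine | COc1cc(Br)c2[C@H](c3cc(OC)cc(OC)c3)N(N=O)[C@@H](c3ccc(OC)c4c3O[C@H](c3ccc(OC)cc3OC)N(N=O)[C@H]4c3cc(OC)cc(OC)c3)Oc2c1 | intermediate
24 | bis(1,1-diazene) of 23 (both N–N=O groups as N+=N−) | COc1cc(Br)c2[C@H](c3cc(OC)cc(OC)c3)[N+](=[N-])[C@@H](c3ccc(OC)c4c3O[C@H](c3ccc(OC)cc3OC)[N+](=[N-])[C@H]4c3cc(OC)cc(OC)c3)Oc2c1 | intermediate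
25 | (2S,3S)-4-bromo-2-[(2S,3S)-2-(2,4-dimethoxyphenyl)-3-(3,5-dimethoxyphenyl)-4-methoxy-2,3-dihydro-1-benzofuran-7-yl]-3-(3,5-dimethoxyphenyl)-6-methoxy-2,3-dihydro-1-benzofuran | COc1cc(Br)c2[C@H](c3cc(OC)cc(OC)c3)[C@@H](c3ccc(OC)c4c3O[C@H](c3ccc(OC)cc3OC)[C@H]4c3cc(OC)cc(OC)c3)Oc2c1 | intermediate
26 | octaphenol corresponding to 25 (all eight OMe as OH; 2S,3S in both dihydrofurans) | Oc1cc(Br)c2[C@H](c3cc(O)cc(O)c3)[C@@H](c3ccc(O)c4c3O[C@H](c3ccc(O)cc3O)[C@H]4c3cc(O)cc(O)c3)Oc2c1 | intermediate
27 | octaacetate of 26 | CC(=O)Oc1cc(Br)c2[C@H](c3cc(OC(C)=O)cc(OC(C)=O)c3)[C@@H](c3ccc(OC(C)=O)c4c3O[C@H](c3ccc(OC(C)=O)cc3OC(C)=O)[C@H]4c3cc(OC(C)=O)cc(OC(C)=O)c3)Oc2c1 | intermediate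
28 | 4-acetoxystyrene (4-ethenylphenyl acetate) | CC(=O)Oc1ccc(C=C)cc1 | starting material
29 | nonaacetate of the target | CC(=O)Oc1ccc(/C=C/c2cc(OC(C)=O)cc3c2[C@H](c2cc(OC(C)=O)cc(OC(C)=O)c2)[C@@H](c2ccc(OC(C)=O)c4c2O[C@H](c2ccc(OC(C)=O)cc2OC(C)=O)[C@H]4c2cc(OC(C)=O)cc(OC(C)=O)c2)O3)cc1 | intermediate
30 | CNP0397447.1 | Oc1ccc(/C=C/c2cc(O)cc3c2[C@H](c2cc(O)cc(O)c2)[C@@H](c2ccc(O)c4c2O[C@H](c2ccc(O)cc2O)[C@H]4c2cc(O)cc(O)c2)O3)cc1 | target

## Step count and risks

Total step count: 19. Longest linear sequence: 12 steps (4 → 30 through steps 2–7 and 14–19, or 14 → 30 through steps 8–19).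

**Risk 1 – step 15 (the labelled step).** The reduction may stop at the N-amino oxazine or run on to N–N cleavage instead of passing through the diazene. The aminal may also open hydrolytically in hot aqueous base before N2 is lost, and the radical pair may lose configuration at C3/C3′ if it escapes immediate collapse.

Fallback (known chemistry; sets out from 7 and 16, returns at 26): the C3 centres are set instead by enantioselective Rh(II)-catalysed intramolecular C–H insertion of diaryl carbenes into benzylic ether C–H bonds, a known route to cis-2,3-diaryl-2,3-dihydrobenzofurans.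
- Aryllithium 7 is added to 3,5-dimethoxybenzonitrile to give (3,5-dimethoxyphenyl)[3-(dimethoxymethyl)-6-methoxy-2-(methoxymethoxy)phenyl]methanimine F1.
- Aqueous HCl hydrolyses imine, acetal and MOM ether to 3-(3,5-dimethoxybenzoyl)-2-hydroxy-4-methoxybenzaldehyde F2.
- O-Alkylation with 2,4-dimethoxybenzyl chloride (K2CO3, DMF) gives 3-(3,5-dimethoxybenzoyl)-2-[(2,4-dimethoxyphenyl)methoxy]-4-methoxybenzaldehyde F3.
- NaBH4 reduces only the aldehyde to (3,5-dimethoxyphenyl){2-[(2,4-dimethoxyphenyl)methoxy]-3-(hydroxymethyl)-6-methoxyphenyl}methanone F4.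
- In parallel, 16 and two equivalents of Grignard reagent 19 give 3-bromo-2-[(3,5-dimethoxyphenyl)(hydroxy)methyl]-5-methoxyphenol F5, which MnO2 oxidises to (2-bromo-6-hydroxy-4-methoxyphenyl)(3,5-dimethoxyphenyl)methanone F6.
- Mitsunobu etherification of F6 with F4 (PPh3, DIAD) gives the diketone bis(benzyl aryl ether) F7.
- Hydrazine converts it into the bis-hydrazone F8, and MnO2 into the bis(diaryldiazomethane) F9.
- A chiral Rh(II) carboxylate of the PTAD type (enantiomer chosen for 3S) effects both insertions to the cis,cis-bis(dihydrobenzofuran) F10.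
- BBr3 under the conditions of step 16 removes the methyl ethers and epimerises C2 and C2′ to trans, which gives 26.

**Risk 2 – step 6.** The ring–chain mixture may not funnel cleanly into the N-nitroso oxazine. Competing processes are C-nitrosation or nitration of the electron-rich phenol ring of the chain tautomer and hydrolysis back to amine and aldehyde.

Fallback (sets out from 9 and 10, returns at 12): the N–N=O group is installed on a true secondary amine and the ring is closed afterwards by oxidation.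
- Reductive amination of 10 with 9 (NaBH(OAc)3) gives 2-[(S)-(3,5-dimethoxyphenyl){[(2,4-dimethoxyphenyl)methyl]amino}methyl]-6-(dimethoxymethyl)-3-methoxyphenol F11.
- t-BuONO gives N-[(S)-(3,5-dimethoxyphenyl)[3-(dimethoxymethyl)-2-hydroxy-6-methoxyphenyl]methyl]-N-[(2,4-dimethoxyphenyl)methyl]nitrous amide F12.
- DDQ oxidises the 2,4-dimethoxybenzylic C–H bond next to nitrogen and the phenol captures the cation, closing the oxazine to 12.

**Risk 3 – step 4.** The hindered, internally chelated 2,6-dioxygenated aryllithium may add through the open transition state with poor or reversed facial selectivity, or attack sulfur.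

Fallback (sets out from 7, returns at 8): the polarity of the C–C bond formation is reversed so that the well-behaved closed transition state of step 12 is used.
- Aryllithium 7 is quenched with DMF to give 3-(dimethoxymethyl)-6-methoxy-2-(methoxymethoxy)benzaldehyde F13.
- Condensation with 2 (Ti(OEt)4) gives (R,E)-N-[3-(dimethoxymethyl)-6-methoxy-2-(methoxymethoxy)benzylidene]-2-methylpropane-2-sulfinamide F14.
- Addition of Grignard reagent 19 in CH2Cl2 at −48 °C should give 8 with the same sulfur and carbon configurations.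

## Further compounds

F1 | step 15 | (3,5-dimethoxyphenyl)[3-(dimethoxymethyl)-6-methoxy-2-(methoxymethoxy)phenyl]methanimine | COCOc1c(C(=N)c2cc(OC)cc(OC)c2)c(OC)ccc1C(OC)OC
F2 | step 15 | 3-(3,5-dimethoxybenzoyl)-2-hydroxy-4-methoxybenzaldehyde | COc1cc(OC)cc(C(=O)c2c(OC)ccc(C=O)c2O)c1
F3 | step 15 | 3-(3,5-dimethoxybenzoyl)-2-[(2,4-dimethoxyphenyl)methoxy]-4-methoxybenzaldehyde | COc1ccc(COc2c(C=O)ccc(OC)c2C(=O)c2cc(OC)cc(OC)c2)c(OC)c1
F4 | step 15 | (3,5-dimethoxyphenyl){2-[(2,4-dimethoxyphenyl)methoxy]-3-(hydroxymethyl)-6-methoxyphenyl}methanone | COc1ccc(COc2c(CO)ccc(OC)c2C(=O)c2cc(OC)cc(OC)c2)c(OC)c1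
F5 | step 15 | 3-bromo-2-[(3,5-dimethoxyphenyl)(hydroxy)methyl]-5-methoxyphenol | COc1cc(O)c(C(O)c2cc(OC)cc(OC)c2)c(Br)c1
F6 | step 15 | (2-bromo-6-hydroxy-4-methoxyphenyl)(3,5-dimethoxyphenyl)methanone | COc1cc(O)c(C(=O)c2cc(OC)cc(OC)c2)c(Br)c1
F7 | step 15 | diketone bis(benzyl aryl ether) from F4 and F6 | COc1ccc(COc2c(COc3cc(OC)cc(Br)c3C(=O)c3cc(OC)cc(OC)c3)ccc(OC)c2C(=O)c2cc(OC)cc(OC)c2)c(OC)c1
F8 | step 15 | bis-hydrazone of F7 | COc1ccc(COc2c(COc3cc(OC)cc(Br)c3C(=NN)c3cc(OC)cc(OC)c3)ccc(OC)c2C(=NN)c2cc(OC)cc(OC)c2)c(OC)c1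
F9 | step 15 | bis(diaryldiazomethane) from F8 | COc1ccc(COc2c(COc3cc(OC)cc(Br)c3C(=[N+]=[N-])c3cc(OC)cc(OC)c3)ccc(OC)c2C(=[N+]=[N-])c2cc(OC)cc(OC)c2)c(OC)c1
F10 | step 15 | (2R,3S)-4-bromo-2-[(2R,3S)-2-(2,4-dimethoxyphenyl)-3-(3,5-dimethoxyphenyl)-4-methoxy-2,3-dihydro-1-benzofuran-7-yl]-3-(3,5-dimethoxyphenyl)-6-methoxy-2,3-dihydro-1-benzofuran (cis,cis) | COc1cc(Br)c2[C@H](c3cc(OC)cc(OC)c3)[C@H](c3ccc(OC)c4c3O[C@@H](c3ccc(OC)cc3OC)[C@H]4c3cc(OC)cc(OC)c3)Oc2c1
F11 | step 6 | 2-[(S)-(3,5-dimethoxyphenyl){[(2,4-dimethoxyphenyl)methyl]amino}methyl]-6-(dimethoxymethyl)-3-methoxyphenol | COc1ccc(CN[C@@H](c2cc(OC)cc(OC)c2)c2c(OC)ccc(C(OC)OC)c2O)c(OC)c1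
F12 | step 6 | N-[(S)-(3,5-dimethoxyphenyl)[3-(dimethoxymethyl)-2-hydroxy-6-methoxyphenyl]methyl]-N-[(2,4-dimethoxyphenyl)methyl]nitrous amide | COc1ccc(CN(N=O)[C@@H](c2cc(OC)cc(OC)c2)c2c(OC)ccc(C(OC)OC)c2O)c(OC)c1
F13 | step 4 | 3-(dimethoxymethyl)-6-methoxy-2-(methoxymethoxy)benzaldehyde | COCOc1c(C=O)c(OC)ccc1C(OC)OC
F14 | step 4 | (R,E)-N-[3-(dimethoxymethyl)-6-methoxy-2-(methoxymethoxy)benzylidene]-2-methylpropane-2-sulfinamide | CC(C)(C)[S@@](=O)/N=C/c1c(OC)ccc(C(OC)OC)c1OCOC
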